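**Strategy.** The route rests on cutting the C3–C4 bond of ring C. C3 is benzylic to ring B and adjacent to the C4 carbonyl carried by ring A, so a C4 acyl electrophile and a racemic C3 benzylic chloride, tied together through the O1–C2 ether, can be joined by chiral nickel catalysis under reducing conditions. That single operation closes the pyranone ring, forms the only new skeletal bond and sets the lone C3 stereocentre as R, from either enantiomer of the chloride. The precursor is a ring A S-2-pyridyl thiobenzoate (two MOM ethers, the 6-prenyl group) whose ortho oxygen carries a 2-chloro-2-arylethyl chain; ring B holds the geranyl group and a tert-butyl carbonate.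

Key step: step 12

Remarks on the chemistry:
- Abbreviations: prenyl = 3-methylbut-2-en-1-yl; geranyl = (2E)-3,7-dimethylocta-2,6-dien-1-yl; MOM = methoxymethyl; Boc = tert-butoxycarbonyl.
- The target SMILES corresponds to the (3R)-isoflavanone (CIP order at C3: C4 > C2 > aryl > H).
- The sense of induction of the bis(oxazoline) ligand on this tethered substrate is checked in a first run. Both enantiomers are equally available; the route is written for the one that gives the (R)-ketone.
- Compounds 1, 3, 8 and 9 are taken as commercial.

**Step 1**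
Reactants: 1 2,4,6-trihydroxybenzaldehyde
Product: 2 2-hydroxy-4,6-bis(methoxymethoxy)benzaldehyde
Conditions: MOMCl (2.2 equiv), iPr2NEt, CH2Cl2, 0 °C → rt
Reagents that add atoms: chloromethyl methyl ether, COCCl
Why: Williamson-type O-alkylation with an α-chloro ether: the para hydroxyl and one of the two equivalent ortho hydroxyls react, while the last ortho hydroxyl stays locked in a hydrogen bond to the formyl oxygen and is left free.

**Step 2**
Reactants: 2 2-hydroxy-4,6-bis(methoxymethoxy)benzaldehyde; 3 prenyl bromide
Product: 4 2,4-bis(methoxymethoxy)-6-(3-methylbut-2-enyloxy)benzaldehyde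
Conditions: K2CO3, DMF, rt
Reagents that add atoms: none
Why: Williamson ether synthesis: the chelated phenoxide is alkylated at oxygen by the primary allylic bromide in a dipolar aprotic solvent, which favours O- over C-alkylation.

**Step 3**
Reactants: 4 2,4-bis(methoxymethoxy)-6-(3-methylbut-2-enyloxy)benzaldehyde
Product: 7 6-hydroxy-2,4-bis(methoxymethoxy)-3-(3-methylbut-2-enyl)benzaldehyde, via ortho-Claisen dienone 5 (not isolated), via para-dienone 6 (not isolated)
Conditions: PhNEt2, 195 °C, sealed tube, argon
Reagents that add atoms: none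
Why: Tandem aromatic Claisen–Cope (para-Claisen) rearrangement: the [3,3] shift to the only free ortho carbon gives dienone 5 with a reversed prenyl group, a second [3,3] shift carries it as a normal prenyl group to the para carbon between the two MOM ethers (6), and enolisation restores the arene, as known for the corresponding acetophenone series.

**Step 4**
Reactants: 8 4'-hydroxyacetophenone; 9 geranyl bromide
Product: 10 3'-geranyl-4'-hydroxyacetophenone
Conditions: NaH (1.0 equiv), toluene, 0 °C → rt
Reagents that add atoms: none
Why: Ortho C-alkylation of a phenoxide: in a non-polar solvent the sodium phenoxide reacts as a tight ion pair at the carbon next to oxygen (the para position is blocked), by SN2 attack at the primary allylic carbon so that the E geometry is kept; the O-geranyl ether is the expected by-product and is separated.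

**Step 5**
Reactants: 10 3'-geranyl-4'-hydroxyacetophenone
Product: 11 4-acetyl-2-geranylphenyl tert-butyl carbonate
Conditions: Boc2O, DMAP (cat.), CH2Cl2, rt
Reagents that add atoms: di-tert-butyl dicarbonate, CC(C)(C)OC(=O)OC(=O)OC(C)(C)C
Why: DMAP-catalysed acylation of the phenol by the dicarbonate gives the aryl tert-butyl carbonate, which makes ring B electron-poor for the later benzylic chloride.

**Step 6**
Reactants: 11 4-acetyl-2-geranylphenyl tert-butyl carbonate
Product: 13 4-(bromoacetyl)-2-geranylphenyl tert-butyl carbonate, via trimethylsilyl enol ether 12 (not isolated)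
Conditions: LiN(SiMe3)2, Me3SiCl, THF, −78 °C; then NBS, −78 → 0 °C
Reagents that add atoms: chlorotrimethylsilane, C[Si](C)(C)Cl (silicon is held only in 12); N-bromosuccinimide, O=C1CCC(=O)N1Br
Why: Kinetic enolisation with in situ O-silylation followed by electrophilic bromination of the silyl enol ether: 12 is far more nucleophilic toward NBS than the trisubstituted alkenes, and the hindered amide base at −78 °C should leave the carbonate alone.

**Step 7**
Reactants: 7 6-hydroxy-2,4-bis(methoxymethoxy)-3-(3-methylbut-2-enyl)benzaldehyde; 13 4-(bromoacetyl)-2-geranylphenyl tert-butyl carbonate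
Product: 14 tert-butyl 4-{2-[2-formyl-3,5-bis(methoxymethoxy)-4-(3-methylbut-2-enyl)phenoxy]acetyl}-2-geranylphenyl carbonate
Conditions: K2CO3, acetone, rt
Reagents that add atoms: none
Why: Williamson ether synthesis with a phenacyl bromide: the acidic chelated phenol is alkylated at room temperature by this very reactive SN2 electrophile, under conditions mild enough that aldol cyclisation of the product to a benzofuran and carbonate transfer should stay slow.

**Step 8**
Reactants: 14 the keto aldehyde
Product: 15 2-{2-[4-(tert-butoxycarbonyloxy)-3-geranylphenyl]-2-oxoethoxy}-4,6-bis(methoxymethoxy)-5-(3-methylbut-2-enyl)benzoic acid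
Conditions: NaClO2, NaH2PO4, 2-methyl-2-butene (large excess), t-BuOH/THF/H2O, 0 °C → rt
Reagents that add atoms: sodium chlorite, [Na+].[O-]Cl=O
Why: Pinnick oxidation: buffered chlorous acid oxidises only the aldehyde, and the large excess of 2-methyl-2-butene traps hypochlorous acid before it can touch the side-chain alkenes or the electron-rich arene.

**Step 9**
Reactants: 15 the keto acid
Product: 16 racemic 2-{2-[4-(tert-butoxycarbonyloxy)-3-geranylphenyl]-2-hydroxyethoxy}-4,6-bis(methoxymethoxy)-5-(3-methylbut-2-enyl)benzoic acid
Conditions: NaBH4, THF/EtOH, 0 °C; aq. NaH2PO4 work-up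
Reagents that add atoms: none
Why: Borohydride reduction of the α-aryloxy aryl ketone while the carboxylate is inert; the new carbinol centre (the future C3) forms as a racemate, which is all that the stereoconvergent ring closure needs.

**Step 10**
Reactants: 16 the racemic hydroxy acid
Product: 17 racemic S-(pyridin-2-yl) 2-{2-[4-(tert-butoxycarbonyloxy)-3-geranylphenyl]-2-hydroxyethoxy}-4,6-bis(methoxymethoxy)-5-(3-methylbut-2-enyl)benzenecarbothioate
Conditions: PPh3, 2,2'-dipyridyl disulfide, CH2Cl2, rt; used at once
Reagents that add atoms: 2,2'-dipyridyl disulfide, c1ccc(SSc2ccccn2)nc1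
Why: Mukaiyama redox condensation, the thioester-forming stage of the Corey–Nicolaou procedure: the acyloxyphosphonium ion is captured by 2-pyridinethiolate much faster than by the unactivated secondary hydroxyl, so the hydroxy acid should give the S-2-pyridyl thioester without protection.

**Step 11**
Reactants: 17 the racemic hydroxy thioester
Product: 18 racemic S-(pyridin-2-yl) 2-{2-chloro-2-[4-(tert-butoxycarbonyloxy)-3-geranylphenyl]ethoxy}-4,6-bis(methoxymethoxy)-5-(3-methylbut-2-enyl)benzenecarbothioate
Conditions: PPh3, NCS (premixed), THF, 0 °C → rt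
Reagents that add atoms: N-chlorosuccinimide, O=C1CCC(=O)N1Cl
Why: Appel-type chlorination: the chlorophosphonium salt preformed from PPh3 and NCS activates the benzylic hydroxyl and chloride displaces it under neutral conditions that spare thioester, MOM ethers, carbonate and alkenes; the flanking aryloxy group and the para carbonate should make the chloride stable enough to handle.

**Step 12**
Reactants: 18 the racemic chloro thioester
Product: 19 (3R)-3-[4-(tert-butoxycarbonyloxy)-3-geranylphenyl]-5,7-bis(methoxymethoxy)-6-(3-methylbut-2-enyl)chroman-4-one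
Conditions: NiCl2(dme) (10 mol%), chiral 2,2'-(propane-2,2-diyl)bis(4-phenyl-4,5-dihydrooxazole) (22 mol%, using the enantiomer that gives 19), Mn powder (3 equiv), 2,6-dimethylbenzoic acid (0.75 equiv), 3 Å MS, DMA/THF, 20 °C, 0.02 M, slow addition of 18
Reagents that add atoms: none
Why: Proposed new method: Zerovalent nickel bearing the bis(oxazoline) should insert into the C(acyl)–S bond of the 2-pyridyl thioester, and a low-valent nickel species then abstracts chlorine to give a planar benzylic radical at C3, which the chiral acyl nickel of the same molecule captures before reductive elimination forms C3–C4 and Mn returns nickel to its low-valent state. The closest known reaction type is the intermolecular nickel/bis(oxazoline)-catalysed enantioconvergent reductive coupling of acyl electrophiles with racemic secondary benzylic chlorides, together with nickel-catalysed reductive ketone syntheses from 2-pyridyl thioesters; the ring-closing version on one chain is new. Ring C, the six-membered pyranone, closes in a 6-exo-trig sense at the acyl carbon (its carbonyl oxygen stays outside the ring), formally by reductive elimination from a seven-membered acyl(benzyl)nickel metallacycle. The C3 stereocentre is set by the ligand on nickel at the radical-capture and reductive-elimination stage, both enantiomers of 18 converging through the same radical, and the non-basic medium should leave the α-aryl ketone configurationally intact. The step needs cyclisation to win over β-aryloxy elimination, benzylic dimerisation and attack of released thiolate on the chloride: the tether keeps the acyl nickel next to the radical, the para carbonate and the chloride (not bromide) leaving group hold back ionisation and premature activation of the benzylic carbon, and high dilution with slow addition holds intermolecular paths down.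

**Step 13**
Reactants: 19 the (3R)-protected isoflavanone
Product: 20 (3R)-3-(3-geranyl-4-hydroxyphenyl)-5,7-dihydroxy-6-(3-methylbut-2-enyl)chroman-4-one (CNP0165005.1)
Conditions: HCl (3 M in MeOH), THF, 0 °C → rt, stopped at full conversion
Reagents that add atoms: none
Why: Acid-catalysed transacetalisation of the two MOM ethers with methanol and acidolysis of the aryl tert-butyl carbonate in one operation; no base is present, so the base-labile C3 centre should be kept, and the low temperature limits cyclisation of the side chains onto the freed phenols.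

**Compound list**

1 | 2,4,6-trihydroxybenzaldehyde | O=Cc1c(O)cc(O)cc1O | starting material
2 | 2-hydroxy-4,6-bis(methoxymethoxy)benzaldehyde | COCOc1cc(O)c(C=O)c(OCOC)c1 | intermediate
3 | prenyl bromide (1-bromo-3-methylbut-2-ene) | CC(C)=CCBr | starting material
4 | 2,4-bis(methoxymethoxy)-6-(3-methylbut-2-enyloxy)benzaldehyde | COCOc1cc(OCC=C(C)C)c(C=O)c(OCOC)c1 | intermediate
5 | ortho-Claisen dienone (not isolated): 2,4-bis(methoxymethoxy)-5-(2-methylbut-3-en-2-yl)-6-oxocyclohexa-1,3-diene-1-carbaldehyde | O=CC1=C(OCOC)C=C(OCOC)C(C(C)(C)C=C)C1=O | intermediate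
6 | para-dienone (not isolated): 2,4-bis(methoxymethoxy)-3-(3-methylbut-2-enyl)-6-oxocyclohexa-1,4-diene-1-carbaldehyde | O=CC1=C(OCOC)C(CC=C(C)C)C(OCOC)=CC1=O | intermediate
7 | 6-hydroxy-2,4-bis(methoxymethoxy)-3-(3-methylbut-2-enyl)benzaldehyde | COCOc1cc(O)c(C=O)c(OCOC)c1CC=C(C)C | intermediate
8 | 4'-hydroxyacetophenone | CC(=O)c1ccc(O)cc1 | starting material
9 | geranyl bromide | CC(C)=CCC/C(C)=C/CBr | starting material
10 | 3'-geranyl-4'-hydroxyacetophenone | CC(C)=CCC/C(C)=C/Cc1cc(C(C)=O)ccc1O | intermediate
11 | 4-acetyl-2-geranylphenyl tert-butyl carbonate | CC(C)=CCC/C(C)=C/Cc1cc(C(C)=O)ccc1OC(=O)OC(C)(C)C | intermediate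
12 | trimethylsilyl enol ether of 11 (not isolated): tert-butyl 2-geranyl-4-[1-(trimethylsilyloxy)ethenyl]phenyl carbonate | CC(C)=CCC/C(C)=C/Cc1cc(C(=C)O[Si](C)(C)C)ccc1OC(=O)OC(C)(C)C | intermediate
13 | 4-(bromoacetyl)-2-geranylphenyl tert-butyl carbonate | CC(C)=CCC/C(C)=C/Cc1cc(C(=O)CBr)ccc1OC(=O)OC(C)(C)C | intermediate
14 | tert-butyl 4-{2-[2-formyl-3,5-bis(methoxymethoxy)-4-(3-methylbut-2-enyl)phenoxy]acetyl}-2-geranylphenyl carbonate | CC(C)=CCC/C(C)=C/Cc1cc(C(=O)COc2cc(OCOC)c(CC=C(C)C)c(OCOC)c2C=O)ccc1OC(=O)OC(C)(C)C | intermediate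
15 | 2-{2-[4-(tert-butoxycarbonyloxy)-3-geranylphenyl]-2-oxoethoxy}-4,6-bis(methoxymethoxy)-5-(3-methylbut-2-enyl)benzoic acid | CC(C)=CCC/C(C)=C/Cc1cc(C(=O)COc2cc(OCOC)c(CC=C(C)C)c(OCOC)c2C(=O)O)ccc1OC(=O)OC(C)(C)C | intermediate
16 | racemic 2-{2-[4-(tert-butoxycarbonyloxy)-3-geranylphenyl]-2-hydroxyethoxy}-4,6-bis(methoxymethoxy)-5-(3-methylbut-2-enyl)benzoic acid | CC(C)=CCC/C(C)=C/Cc1cc(C(O)COc2cc(OCOC)c(CC=C(C)C)c(OCOC)c2C(=O)O)ccc1OC(=O)OC(C)(C)C | intermediate
17 | racemic S-(pyridin-2-yl) 2-{2-[4-(tert-butoxycarbonyloxy)-3-geranylphenyl]-2-hydroxyethoxy}-4,6-bis(methoxymethoxy)-5-(3-methylbut-2-enyl)benzenecarbothioate | CC(C)=CCC/C(C)=C/Cc1cc(C(O)COc2cc(OCOC)c(CC=C(C)C)c(OCOC)c2C(=O)Sc2ccccn2)ccc1OC(=O)OC(C)(C)C | intermediate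
18 | racemic S-(pyridin-2-yl) 2-{2-chloro-2-[4-(tert-butoxycarbonyloxy)-3-geranylphenyl]ethoxy}-4,6-bis(methoxymethoxy)-5-(3-methylbut-2-enyl)benzenecarbothioate | CC(C)=CCC/C(C)=C/Cc1cc(C(Cl)COc2cc(OCOC)c(CC=C(C)C)c(OCOC)c2C(=O)Sc2ccccn2)ccc1OC(=O)OC(C)(C)C | intermediate
19 | (3R)-3-[4-(tert-butoxycarbonyloxy)-3-geranylphenyl]-5,7-bis(methoxymethoxy)-6-(3-methylbut-2-enyl)chroman-4-one | CC(C)=CCC/C(C)=C/Cc1cc([C@@H]2COc3cc(OCOC)c(CC=C(C)C)c(OCOC)c3C2=O)ccc1OC(=O)OC(C)(C)C | intermediate
20 | (3R)-3-(3-geranyl-4-hydroxyphenyl)-5,7-dihydroxy-6-(3-methylbut-2-enyl)chroman-4-one | CC(C)=CCC/C(C)=C/Cc1cc([C@@H]2COc3cc(O)c(CC=C(C)C)c(O)c3C2=O)ccc1O | target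

**Step count and risk**

Total steps: 13. Longest linear sequence: 10 steps (steps 1–3 and 7–13; the ring B branch, steps 4–6 and 7–13, is equally long).

Steps most likely to fail:

1. Step 12 (proposed new method). What may go wrong:
   - β-elimination of the ring A aryloxide if nickel engages the benzylic carbon before the thioester;
   - intermolecular coupling or benzylic dimerisation instead of ring closure;
   - S-alkylation of the chloride by released thiolate;
   - weak enantiocontrol because the tether distorts the radical-capture geometry.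

   Fallback (known chemistry; sets out from 14, returns at 19): an N-heterocyclic-carbene-catalysed intramolecular crossed benzoin reaction of 14 (triazolium precatalyst, catalytic DBU, THF) should give racemic 3-[4-(tert-butoxycarbonyloxy)-3-geranylphenyl]-3-hydroxy-5,7-bis(methoxymethoxy)-6-(3-methylbut-2-enyl)chroman-4-one F1. Dehydration of this tertiary α-ketol across C2–C3 (Burgess reagent, THF, 50 °C) should give the isoflavone 3-[4-(tert-butoxycarbonyloxy)-3-geranylphenyl]-5,7-bis(methoxymethoxy)-6-(3-methylbut-2-enyl)chromen-4-one F2. Asymmetric transfer hydrogenation (RuCl(p-cymene)[(R,R)-TsDPEN], HCO2H/Et3N, EtOAc, 40 °C) reduces C2=C3 and then C4=O with dynamic kinetic resolution at the base-labile C3, and should give the cis-(3R,4R)-3-[4-(tert-butoxycarbonyloxy)-3-geranylphenyl]-5,7-bis(methoxymethoxy)-6-(3-methylbut-2-enyl)chroman-4-ol F3; the catalyst antipode is chosen by the usual aryl-ketone model and reversed if needed. Buffered Dess–Martin oxidation (NaHCO3, CH2Cl2, 0 °C) then restores the C4 ketone without touching C3 and gives 19.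

2. Step 10. What may go wrong: the activated carboxyl is captured by the internal secondary hydroxyl (seven-membered lactone), or acyl transfer at the doubly ortho-substituted acid is so slow that the free hydroxyl interferes.

   Fallback (sets out from 15, returns at 17): the order of events is reversed. The keto acid 15, which has no hydroxyl group, is converted with PPh3/2,2'-dipyridyl disulfide into S-(pyridin-2-yl) 2-{2-[4-(tert-butoxycarbonyloxy)-3-geranylphenyl]-2-oxoethoxy}-4,6-bis(methoxymethoxy)-5-(3-methylbut-2-enyl)benzenecarbothioate F4. The ketone alone is then reduced under Luche conditions (NaBH4, CeCl3·7H2O, MeOH/THF, −78 °C), where the activated α-aryloxy aryl ketone should react far faster than the hindered thioester, giving 17 cold for immediate chlorination in step 11.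

3. Step 13. What may go wrong: partial loss of the C3 configuration by acid-catalysed enolisation, and acid-induced cyclisation of the prenyl or geranyl chains onto the freed ortho phenols, during the longer exposure that the carbonate needs.

   Fallback (sets out from 19, returns at 20): the two kinds of protecting group are removed in separate, mechanistically different operations. ZnBr2/n-PrSH in CH2Cl2 at 0 °C (Lewis-acid-assisted capture of the methoxymethyl groups by the thiol, expected to be complete within minutes) should give (3R)-3-[4-(tert-butoxycarbonyloxy)-3-geranylphenyl]-5,7-dihydroxy-6-(3-methylbut-2-enyl)chroman-4-one F5. The carbonate is then cleaved by a brief anhydrous acidolysis (CF3CO2H/CH2Cl2, iPr3SiH as cation trap, 0 °C) to give 20.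

**Further compounds**

F1 | step 12 | racemic 3-[4-(tert-butoxycarbonyloxy)-3-geranylphenyl]-3-hydroxy-5,7-bis(methoxymethoxy)-6-(3-methylbut-2-enyl)chroman-4-one | CC(C)=CCC/C(C)=C/Cc1cc(C2(O)COc3cc(OCOC)c(CC=C(C)C)c(OCOC)c3C2=O)ccc1OC(=O)OC(C)(C)C
F2 | step 12 | 3-[4-(tert-butoxycarbonyloxy)-3-geranylphenyl]-5,7-bis(methoxymethoxy)-6-(3-methylbut-2-enyl)chromen-4-one | CC(C)=CCC/C(C)=C/Cc1cc(-c2coc3cc(OCOC)c(CC=C(C)C)c(OCOC)c3c2=O)ccc1OC(=O)OC(C)(C)C
F3 | step 12 | (3R,4R)-3-[4-(tert-butoxycarbonyloxy)-3-geranylphenyl]-5,7-bis(methoxymethoxy)-6-(3-methylbut-2-enyl)chroman-4-ol (cis) | CC(C)=CCC/C(C)=C/Cc1cc([C@@H]2COc3cc(OCOC)c(CC=C(C)C)c(OCOC)c3[C@@H]2O)ccc1OC(=O)OC(C)(C)C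
F4 | step 10 | S-(pyridin-2-yl) 2-{2-[4-(tert-butoxycarbonyloxy)-3-geranylphenyl]-2-oxoethoxy}-4,6-bis(methoxymethoxy)-5-(3-methylbut-2-enyl)benzenecarbothioate | CC(C)=CCC/C(C)=C/Cc1cc(C(=O)COc2cc(OCOC)c(CC=C(C)C)c(OCOC)c2C(=O)Sc2ccccn2)ccc1OC(=O)OC(C)(C)C
F5 | step 13 | (3R)-3-[4-(tert-butoxycarbonyloxy)-3-geranylphenyl]-5,7-dihydroxy-6-(3-methylbut-2-enyl)chroman-4-one | CC(C)=CCC/C(C)=C/Cc1cc([C@@H]2COc3cc(O)c(CC=C(C)C)c(O)c3C2=O)ccc1OC(=O)OC(C)(C)C
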